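**Retrosynthetic overview**
1. Target 13 ⇐ tri-O-benzyl ether 12 (BCl3/pentamethylbenzene) ⇐ aryl bromide 10 + methyl acrylate 11 (Heck).
2. Key disconnection, C3–C3a of the dihydrobenzofuran: 10 ⇐ (R)-flavanone 7 by oxidative ring contraction. The ketone α-carbon is made electrophilic as an α-iodanyl ketal (enolonium equivalent) and the electron-rich ring A migrates onto it; C4 becomes the ester carbon.
3. C2 is set first, in 7, by asymmetric conjugate arylation of chromone 5 with boronic acid 6; the ring contraction relays it to C3 (trans).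
4. Chromone 5 ⇐ acetophenone 3 (enaminone, then cyclisation) ⇐ 1-(2,3-dihydroxyphenyl)ethanone 1 (benzylation, bromination).
5. Ring order: both benzene rings are bought; the pyranone ring is closed first and is then contracted to the dihydrofuran ring.

Assumption: (S)-t-BuPyOx with Pd(OCOCF3)2 is taken to deliver the aryl group to the chromone face that gives (R)-7 (by analogy with its sense on cyclic enones); if the opposite sense is found, the (R)-ligand is used with nothing else changed.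

**Step 1**
Reactants: 1 1-(2,3-dihydroxyphenyl)ethanone
Product: 2 1-[3-(benzyloxy)-2-hydroxyphenyl]ethanone
Conditions: NaH (2.2 equiv), DMSO, rt; BnBr (1.0 equiv), rt; then 1 M HCl
Reagents that add atoms: benzyl bromide, BrCc1ccccc1
Why: Williamson ether synthesis on the catecholate dianion, in which the 3-oxide (neither conjugated to nor chelated by the acetyl group) is the more nucleophilic oxygen and takes the single benzyl group; no stereocentre is involved.

**Step 2**
Reactants: 2 1-[3-(benzyloxy)-2-hydroxyphenyl]ethanone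
Product: 3 1-[3-(benzyloxy)-5-bromo-2-hydroxyphenyl]ethanone
Conditions: NBS (1.05 equiv), MeCN, 0 °C to rt
Reagents that add atoms: N-bromosuccinimide, O=C1CCC(=O)N1Br
Why: Electrophilic aromatic bromination goes para to the free phenol, which is also meta to the acetyl group, as in the bromination of o-vanillin.

**Step 3**
Reactants: 3 1-[3-(benzyloxy)-5-bromo-2-hydroxyphenyl]ethanone
Product: 5 8-(benzyloxy)-6-bromo-4H-chromen-4-one, via enaminone 4 (not isolated)
Conditions: Me2NCH(OMe)2 (2 equiv), toluene, 100 °C; evaporate; conc. HCl, CH2Cl2, rt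
Reagents that add atoms: N,N-dimethylformamide dimethyl acetal, COC(OC)N(C)C
Why: Enaminone condensation at the methyl ketone followed by acid-promoted intramolecular oxa-Michael addition and loss of dimethylamine is the standard chromone synthesis.

**Step 4**
Reactants: 5 8-(benzyloxy)-6-bromo-4H-chromen-4-one; 6 [3,4-bis(benzyloxy)phenyl]boronic acid (2 equiv)
Product: 7 (2R)-2-[3,4-bis(benzyloxy)phenyl]-8-(benzyloxy)-6-bromo-2,3-dihydro-4H-chromen-4-one
Conditions: Pd(OCOCF3)2 (5 mol%), (S)-t-BuPyOx [(S)-4-tert-butyl-2-(pyridin-2-yl)-4,5-dihydrooxazole] (6 mol%), NH4PF6 (30 mol%), H2O (5 equiv), ClCH2CH2Cl, 60 °C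
Reagents that add atoms: none
Why: Catalytic asymmetric conjugate addition of an aryl–divalent palladium species to the chromone (Hayashi–Miyaura type, pyridine-oxazoline ligand) sets C2 as R by ligand-controlled face selection, and the aryl bromide is untouched because no zerovalent palladium is formed.

**Step 5 (key step)**
Reactants: 7 (2R)-2-[3,4-bis(benzyloxy)phenyl]-8-(benzyloxy)-6-bromo-2,3-dihydro-4H-chromen-4-one
Product: 10 methyl (2R,3R)-7-(benzyloxy)-2-[3,4-bis(benzyloxy)phenyl]-5-bromo-2,3-dihydro-1-benzofuran-3-carboxylate, via dimethyl ketal 8 (not isolated), via iodanyl ketal 9 (not isolated)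
Conditions: PhI(OAc)2 (1.3 equiv), conc. H2SO4 (0.5 equiv), HC(OMe)3 (solvent), 0 °C to rt
Reagents that add atoms: trimethyl orthoformate, COC(OC)OC
Why: Hypervalent-iodine oxidative ring contraction of a flavanone (1,2-aryl shift): the enol ether in equilibrium with ketal 8 is attacked at C3 by trivalent iodine anti to the C2 aryl group to give 9, whose C3 is now a polarity-reversed, electrophilic enolonium equivalent, and ring A migrates from C4 to C3 antiperiplanar to the departing PhI with inversion, so the new C3–aryl bond forms trans to the untouched C2 centre (2R gives 2R,3R) while C4 collapses to the methyl ester.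

**Step 6**
Reactants: 10 methyl (2R,3R)-7-(benzyloxy)-2-[3,4-bis(benzyloxy)phenyl]-5-bromo-2,3-dihydro-1-benzofuran-3-carboxylate; 11 methyl acrylate (1.5 equiv)
Product: 12 methyl (2R,3R)-7-(benzyloxy)-2-[3,4-bis(benzyloxy)phenyl]-5-[(1E)-3-methoxy-3-oxoprop-1-en-1-yl]-2,3-dihydro-1-benzofuran-3-carboxylate
Conditions: Pd2(dba)3 (1.5 mol%), [HP(t-Bu)3]BF4 (6 mol%), Cy2NMe (1.2 equiv), 1,4-dioxane, 70 °C
Reagents that add atoms: none
Why: Mizoroki–Heck coupling through a zerovalent palladium/tri-tert-butylphosphine catalyst gives the (E)-acrylate by syn insertion and syn β-hydride elimination, and the hindered amine base cannot erode the trans arrangement because that is the thermodynamic one and C2 is not touched.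

**Step 7**
Reactants: 12 methyl (2R,3R)-7-(benzyloxy)-2-[3,4-bis(benzyloxy)phenyl]-5-[(1E)-3-methoxy-3-oxoprop-1-en-1-yl]-2,3-dihydro-1-benzofuran-3-carboxylate
Product: 13 methyl (2R,3R)-2-(3,4-dihydroxyphenyl)-7-hydroxy-5-[(1E)-3-methoxy-3-oxoprop-1-en-1-yl]-2,3-dihydro-1-benzofuran-3-carboxylate (CNP0529351.1)
Conditions: BCl3 (6 equiv), pentamethylbenzene (9 equiv), CH2Cl2, −78 °C; then H2O
Reagents that add atoms: none
Why: Lewis-acid cleavage of the three aryl benzyl ethers, with the benzyl cations trapped by pentamethylbenzene (Friedel–Crafts scavenging), is fast at −78 °C and should leave the acrylate double bond, both methyl esters and both stereocentres untouched.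

**Compound list**
1 | 1-(2,3-dihydroxyphenyl)ethanone | CC(=O)c1cccc(O)c1O | starting material
2 | 1-[3-(benzyloxy)-2-hydroxyphenyl]ethanone | CC(=O)c1cccc(OCc2ccccc2)c1O | intermediate
3 | 1-[3-(benzyloxy)-5-bromo-2-hydroxyphenyl]ethanone | CC(=O)c1cc(Br)cc(OCc2ccccc2)c1O | intermediate
4 | (2E)-1-[3-(benzyloxy)-5-bromo-2-hydroxyphenyl]-3-(dimethylamino)prop-2-en-1-one | CN(C)/C=C/C(=O)c1cc(Br)cc(OCc2ccccc2)c1O | intermediate (not isolated)
5 | 8-(benzyloxy)-6-bromo-4H-chromen-4-one | O=c1ccoc2c(OCc3ccccc3)cc(Br)cc12 | intermediate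
6 | [3,4-bis(benzyloxy)phenyl]boronic acid | OB(O)c1ccc(OCc2ccccc2)c(OCc2ccccc2)c1 | starting material
7 | (2R)-2-[3,4-bis(benzyloxy)phenyl]-8-(benzyloxy)-6-bromo-2,3-dihydro-4H-chromen-4-one | O=C1C[C@H](c2ccc(OCc3ccccc3)c(OCc3ccccc3)c2)Oc2c(OCc3ccccc3)cc(Br)cc21 | intermediate
8 | (2R)-2-[3,4-bis(benzyloxy)phenyl]-8-(benzyloxy)-6-bromo-4,4-dimethoxy-3,4-dihydro-2H-chromene | COC1(OC)C[C@H](c2ccc(OCc3ccccc3)c(OCc3ccccc3)c2)Oc2c(OCc3ccccc3)cc(Br)cc21 | intermediate (not isolated)
9 | (2S,3S)-3-[acetoxy(phenyl)-λ3-iodanyl]-2-[3,4-bis(benzyloxy)phenyl]-8-(benzyloxy)-6-bromo-4,4-dimethoxy-3,4-dihydro-2H-chromene (iodine trans to the 2-aryl group; the C2 descriptor changes only through the priority rules) | COC1(OC)[C@@H]([I](OC(C)=O)c3ccccc3)[C@H](c2ccc(OCc3ccccc3)c(OCc3ccccc3)c2)Oc2c(OCc3ccccc3)cc(Br)cc21 | intermediate (not isolated)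
10 | methyl (2R,3R)-7-(benzyloxy)-2-[3,4-bis(benzyloxy)phenyl]-5-bromo-2,3-dihydro-1-benzofuran-3-carboxylate | Brc1cc(OCc3ccccc3)c2c(c1)[C@@H](C(=O)OC)[C@H](c1ccc(OCc3ccccc3)c(OCc3ccccc3)c1)O2 | intermediate
11 | methyl acrylate | C=CC(=O)OC | starting material
12 | methyl (2R,3R)-7-(benzyloxy)-2-[3,4-bis(benzyloxy)phenyl]-5-[(1E)-3-methoxy-3-oxoprop-1-en-1-yl]-2,3-dihydro-1-benzofuran-3-carboxylate | COC(=O)/C=C/c1cc(OCc3ccccc3)c2c(c1)[C@@H](C(=O)OC)[C@H](c1ccc(OCc3ccccc3)c(OCc3ccccc3)c1)O2 | intermediate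
13 | methyl (2R,3R)-2-(3,4-dihydroxyphenyl)-7-hydroxy-5-[(1E)-3-methoxy-3-oxoprop-1-en-1-yl]-2,3-dihydro-1-benzofuran-3-carboxylate | COC(=O)/C=C/c1cc(O)c2c(c1)[C@@H](C(=O)OC)[C@H](c1ccc(O)c(O)c1)O2 | target

**Step count**
Total: 7 steps. Longest linear sequence: 7 steps (1 to 13); 6 and 11 are bought.

**Three steps most likely to fail**

Step 5, the oxidative ring contraction. The electron-rich ring B can migrate instead (isoflavone), the ketal can be dehydrogenated to the flavone, or trivalent iodine can attack the dibenzyloxyphenyl ring. The fallback sets out from 3 and comes back at 10, and builds the dihydrofuran by rhodium-carbenoid C–H insertion instead. Alkylation of 3 with 3,4-bis(benzyloxy)benzyl chloride (K2CO3, DMF, 60 °C) gives 1-{3-(benzyloxy)-2-[(3,4-bis(benzyloxy)phenyl)methoxy]-5-bromophenyl}ethanone F4. The PhI(OAc)2/H2SO4/HC(OMe)3 aryl shift, here on a simple acetophenone with no competing path, gives methyl 2-{3-(benzyloxy)-2-[(3,4-bis(benzyloxy)phenyl)methoxy]-5-bromophenyl}acetate F5. Diazo transfer (4-acetamidobenzenesulfonyl azide, DBU, MeCN) gives methyl 2-{3-(benzyloxy)-2-[(3,4-bis(benzyloxy)phenyl)methoxy]-5-bromophenyl}-2-diazoacetate F6. Rh2(S-PTTL)4 (dirhodium tetrakis[N-phthaloyl-(S)-tert-leucinate], 1 mol%) in toluene at −60 °C inserts the carbenoid into the benzylic ether C–H and sets C2, giving the cis ester methyl (2R,3S)-7-(benzyloxy)-2-[3,4-bis(benzyloxy)phenyl]-5-bromo-2,3-dihydro-1-benzofuran-3-carboxylate F7. NaOMe in MeOH epimerises C3 to the trans ester 10.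

Step 4, the asymmetric conjugate arylation. The 8-benzyloxy chromone and the electron-rich boronic acid (protodeboronation) may give low conversion or low ee. The fallback sets out from 3 and comes back at 7, and replaces catalytic arylation by chalcone cyclisation and kinetic resolution. Claisen–Schmidt condensation of 3 with 3,4-bis(benzyloxy)benzaldehyde (KOH, EtOH, rt) gives the chalcone (2E)-1-[3-(benzyloxy)-5-bromo-2-hydroxyphenyl]-3-[3,4-bis(benzyloxy)phenyl]prop-2-en-1-one F1. NaOAc in refluxing EtOH closes it by oxa-Michael addition to rac-2-[3,4-bis(benzyloxy)phenyl]-8-(benzyloxy)-6-bromo-2,3-dihydro-4H-chromen-4-one F2. Asymmetric transfer hydrogenation with RuCl[(S,S)-TsDPEN](p-cymene) and HCO2H/Et3N in EtOAc, run to about 55% conversion, reduces the (S)-ketone to the cis alcohol (2S,4S)-2-[3,4-bis(benzyloxy)phenyl]-8-(benzyloxy)-6-bromo-3,4-dihydro-2H-chromen-4-ol F3. The unreduced (R)-ketone 7 (at most 50%) is separated by chromatography.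

Step 7, the global debenzylation. BCl3 may also open the benzylic C2–O bond of the dihydrofuran or attack the esters. The fallback sets out from 10 and comes back at 13; it removes the benzyl groups by neutral hydrogenolysis before the alkene exists and makes the acrylate last by Wittig olefination, so it replaces steps 6 and 7. Reductive carbonylation of 10 (Pd(OAc)2, di(1-adamantyl)-n-butylphosphine, CO/H2 1:1 at 5 bar, TMEDA, toluene, 100 °C) gives methyl (2R,3R)-7-(benzyloxy)-2-[3,4-bis(benzyloxy)phenyl]-5-formyl-2,3-dihydro-1-benzofuran-3-carboxylate F8. Hydrogenolysis (H2 1 atm, 10% palladium on carbon (Pd/C), EtOAc, rt, stopped after three equivalents) gives methyl (2R,3R)-2-(3,4-dihydroxyphenyl)-5-formyl-7-hydroxy-2,3-dihydro-1-benzofuran-3-carboxylate F9. Ph3P=CHCO2Me in toluene at 60 °C then gives 13 directly as the (E)-acrylate.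

**Further compounds**
F1 | step 4 | (2E)-1-[3-(benzyloxy)-5-bromo-2-hydroxyphenyl]-3-[3,4-bis(benzyloxy)phenyl]prop-2-en-1-one | O=C(/C=C/c1ccc(OCc2ccccc2)c(OCc2ccccc2)c1)c1cc(Br)cc(OCc2ccccc2)c1O
F2 | step 4 | rac-2-[3,4-bis(benzyloxy)phenyl]-8-(benzyloxy)-6-bromo-2,3-dihydro-4H-chromen-4-one | O=C1CC(c2ccc(OCc3ccccc3)c(OCc3ccccc3)c2)Oc2c(OCc3ccccc3)cc(Br)cc21
F3 | step 4 | (2S,4S)-2-[3,4-bis(benzyloxy)phenyl]-8-(benzyloxy)-6-bromo-3,4-dihydro-2H-chromen-4-ol | O[C@H]1C[C@@H](c2ccc(OCc3ccccc3)c(OCc3ccccc3)c2)Oc2c(OCc3ccccc3)cc(Br)cc21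
F4 | step 5 | 1-{3-(benzyloxy)-2-[(3,4-bis(benzyloxy)phenyl)methoxy]-5-bromophenyl}ethanone | CC(=O)c1cc(Br)cc(OCc2ccccc2)c1OCc1ccc(OCc2ccccc2)c(OCc2ccccc2)c1
F5 | step 5 | methyl 2-{3-(benzyloxy)-2-[(3,4-bis(benzyloxy)phenyl)methoxy]-5-bromophenyl}acetate | COC(=O)Cc1cc(Br)cc(OCc2ccccc2)c1OCc1ccc(OCc2ccccc2)c(OCc2ccccc2)c1
F6 | step 5 | methyl 2-{3-(benzyloxy)-2-[(3,4-bis(benzyloxy)phenyl)methoxy]-5-bromophenyl}-2-diazoacetate | COC(=O)C(=[N+]=[N-])c1cc(Br)cc(OCc2ccccc2)c1OCc1ccc(OCc2ccccc2)c(OCc2ccccc2)c1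
F7 | step 5 | methyl (2R,3S)-7-(benzyloxy)-2-[3,4-bis(benzyloxy)phenyl]-5-bromo-2,3-dihydro-1-benzofuran-3-carboxylate | Brc1cc(OCc3ccccc3)c2c(c1)[C@H](C(=O)OC)[C@H](c1ccc(OCc3ccccc3)c(OCc3ccccc3)c1)O2
F8 | step 7 | methyl (2R,3R)-7-(benzyloxy)-2-[3,4-bis(benzyloxy)phenyl]-5-formyl-2,3-dihydro-1-benzofuran-3-carboxylate | O=Cc1cc(OCc3ccccc3)c2c(c1)[C@@H](C(=O)OC)[C@H](c1ccc(OCc3ccccc3)c(OCc3ccccc3)c1)O2
F9 | step 7 | methyl (2R,3R)-2-(3,4-dihydroxyphenyl)-5-formyl-7-hydroxy-2,3-dihydro-1-benzofuran-3-carboxylate | O=Cc1cc(O)c2c(c1)[C@@H](C(=O)OC)[C@H](c1ccc(O)c(O)c1)O2
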